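3 questions stand on this flask, and you can reach the first with a single rate.

all flasks: gas 93 mM (held)

| run | solid substrate | remark | time |
|---|---|---|---|
| ochre | 0.34 M | run made earlier |  |
| teal | 0.75 M | run made earlier |  |
| flask | 0.50 M |  | 8.0 d |

| run | time / d | target / % | solid substrate / % |
|---|---|---|---|
| ochre | 0.833 | 0.7 | 97.7 |
| ochre | 1.67 | 2.8 | 95.2 |
| ochre | 3.00 | 6.3 | 91.4 |
| ochre | 4.00 | 8.5 | 88.8 |
| ochre | 5.00 | 11.3 | 85.9 |
| ochre | 6.00 | 13.6 | 84.1 |
| teal | 0.500 | 0 | 98.6 |
| teal | 0.833 | 0.7 | 99.1 |
| teal | 1.25 | 0 | 98.3 |
| teal | 1.67 | 1.0 | 98.2 |
| teal | 3.00 | 2.9 | 96.3 |
| teal | 4.00 | 3.8 | 95.1 |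
| teal | 6.00 | 5.9 | 93.4 |

(readings scatter by 0.3 percentage points)

- given per volume of solution although it is solid: solid substrate
- at the start none of partner is dissolved
- the earlier runs were read with a standard deviation of 0.3 percentage points
- steps thought possible: gas <-> partner; partner -> decomposed reagent; dissolved substrate + partner -> target; partner -> side product; solid substrate <-> dissolved substrate
- at the start none of the solid substrate is in solution

- east: doubling the solubility of the solid substrate, all else as stated
- north: doubling the saturation concentration of gas, all else as stated
- west: doubling the dissolution coefficient of the solid substrate, all else as stated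
- south-east: doubling the transfer coefficient of the gas, all else as stated

- how much target there is at 8.0 d, in percent of the solid substrate charged
- the change that raises the amount of target at 8.0 d, in percent of the solid substrate charged most ("none" if none brings more than 2 percentage points) (east / north / west / south-east / none)
- amount of target at 8.0 d, in percent of the solid substrate charged, after north

Climb the time scales that the readings show, from fastest to slowest. On the lowest rung, you read the dissolved pool as the solid lost minus the target. In the ochre run it reads 5.44 mM after 0.833 d and 7.82 mM after 6.00 d, so the pool fills early in the run.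

On the next rung, define r, the target made per litre per day, from the last reading of the ochre run: r = 7.71 mM d⁻¹. The teal run, with a charge twice as large, reads 7.38 mM d⁻¹, so the rate is close to zero-order in the charge.

On the top rung, divide the charge by r, and you get the use-up time of this flask, τ = 64.9 d. That is far longer than the asked time, so I would commit to t/τ = 12.3%. Both runs held the gas at 93 mM, so r says nothing about north.

The forecast gives 12.2%, chooses north and expects 23.5% after it: “North is the robust choice”.

The flask gives 12.7%, against 12.3% from τ. The best change is east, which adds 13 percentage points, while north adds 2.2 points and reaches 15.0%.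

    gas ⇌ partner, rate k1*(csat - [partner]) (kL = 0.280 h⁻¹)
    partner → decomposed reagent (k = 0.0250 h⁻¹)
    dissolved substrate + partner → target (k = 4.90 L mol⁻¹ h⁻¹)
    partner → side product (k = 2.60 h⁻¹)
    solid substrate ⇌ dissolved substrate, rate k5*(cs5 - [dissolved substrate]) while solid is left; crystals form when [dissolved substrate] > cs5 (solubility = 39.0 mM, k = 0.0120 h⁻¹)

At 8.00 d in this flask, dissolved substrate is made, each step taken net, 1.00 times as fast as it is used up. Its pool stands at 1.68% of the solid substrate charged at 4.00 d and 1.69% at 8.00 d. For the neighbour charged with 0.12 M, r over 8.0 d gives 51.4% of its charge, and that neighbour holds 53.1% as target.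

Readings and results are simulated on assumed constants.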